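## Numbering used throughout

1 6-bromovanillin · 2 its methoxymethyl (MOM) ether · 3 dimethyl succinate · 4 paraconic ester (not isolated) · 5 Stobbe half-ester · 6 mixed tert-butyl/methyl bromo diester (key-step precursor) · 7 vanillin · 8 MOM-vanillin · 9 p-toluenesulfonyl hydrazide · 10 N-tosylhydrazone (key-step precursor) · 11 aryldiazomethane (not isolated) · 12 dihydronaphthalene diester (key-step product) · 13 half-ester diphenol · 14 hydroxy acid (not isolated) · 15 lactone · 16 lactol (not isolated) · 17 target

## Analysis of the target

The target 17 is an aryl-dihydronaphthalene lignan. Ring A is the fused phenol ring (C4a, C5, C6, C7, C8, C8a; methoxy on C6, hydroxy on C7), ring B is the 1,2-dihydro ring (C1, C2, C3, C4, C4a, C8a), and a 4-hydroxy-3-methoxyphenyl (guaiacyl) ring hangs on C1. There are two stereocentres, C1 (S) and C2 (R); they are neighbours and trans, with the aryl group on C1 and the formyl group on C2 on opposite faces of ring B. C2 carries the aldehyde, C3 a hydroxymethyl group, and C3=C4 is a styrene double bond conjugated with ring A. The aldehyde is the weak point: its α-carbon C2 is a stereocentre, the C3=C4 bond is β,γ to it and can move into conjugation (C2=C3) with loss of that stereocentre, and loss of the hydrogens on C1 and C2 would give a naphthalene. The allylic alcohol is a vinylogous para-hydroxybenzyl alcohol (the C7 hydroxyl is para to C4a), so it ionises in acid, and it sits 1,4 to the formyl carbon, so 17 can close to a five-membered lactol. The synthesis is hard for three reasons: C1 is a diarylmethine carbon with no heteroatom handle for asymmetric induction; the two neighbouring one-carbon substituents must end at different oxidation levels with the higher one on the sp3 carbon, the opposite of what selective allylic oxidation of a diol gives; and the hydroxy aldehyde tolerates neither acid nor base at the end. The plan rests on C1: it is bonded only to C8a, C2, hydrogen and the pendant ring, so it is the carbonyl carbon of vanillin in disguise, and the rest of ring B (C8a–C4a–C4=C3–C2 with the two exocyclic carbons) is the skeleton of an arylidene succinate.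

## Retrosynthetic reasoning

**17 ⇒ 15 (through 16).** The formyl group of 17 is taken back to the acyl carbon of lactone 15, in which the C2 carbonyl is esterified by the oxygen of the C3 hydroxymethyl group. Cutting here, and not at a protected aldehyde, means the sensitive functions appear only in the last operation. Half-reduction of 15 by an aluminium hydride at low temperature gives lactol 16, the ring-closed tautomer of 17, and nothing has to be deprotected afterwards. The lactone also stores the difference in oxidation level between the two exocyclic carbons. The forward step must stop at the hemiacetal stage and tolerate two free phenols.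

**15 ⇒ 13 (through 14).** Lactone 15 is opened at its alkyl C–O bond to hydroxy acid 14, and the allylic carbinol is taken back to a conjugated methyl ester, which gives half-ester 13. Here the two carboxyl carbons are told apart: in 13 the one on C2 is a free acid and the one on C3 an ester. A hydride reagent that first turns the acid into an inert carboxylate therefore reduces only the cinnamate-type ester. Differentiation by charge is safer than any selective reaction between two esters on this skeleton. The forward reduction must be 1,2-selective, and 14 must close to the five-membered lactone.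

**13 ⇒ 12.** Half-ester 13 comes from the fully protected diester 12, whose C2 ester is tert-butyl and whose phenols are MOM ethers. All three groups fall in one acidolysis. This is the right place for acid: 12 has no allylic C–O bond yet, and the dihydronaphthalene diester core is not acid-sensitive.

**12 ⇒ 6 + 10 (through 11).** Both ring-B bonds to C1 are cut, C1–C8a and C1–C2, which removes C1 with the pendant ring as a carbene. Cutting at C1 rather than at C4–C4a or C2–C3 gives two fragments of similar size that each derive from a vanillin. Ring B and both stereocentres then arise in one step. C3=C4, both carboxyl carbons and the oxygenation of ring A are already present in bromo diester 6. The carbene is to come from tosylhydrazone 10 through diazo compound 11 and is delivered by palladium into the C8a–Br bond of 6. The forward reaction must form C1–C8a by migratory insertion and then C1–C2 by attack of the ester dienolate. The chiral ligand on palladium decides C1, and base equilibration places C2 trans.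

**6 ⇒ 5 ⇒ 2 + 3 (through 4); 2 ⇒ 1.** The C3=C4 bond of 6 is cut by a Stobbe disconnection into aldehyde 2 and diester 3. The condensation passes through lactone 4 and releases the carboxyl on the CH2 arm as the free acid in 5; this is the carboxyl that ends as the formyl carbon. Methylating it would make the two esters alike and force a later selective saponification of a hindered ester next to an epimerisable centre. The acid is therefore capped as a tert-butyl ester, which keeps the distinction the Stobbe reaction provides at no cost in steps. The E geometry of the Stobbe product (aryl cis to the CH2 arm) is the one the annulation needs. Aldehyde 2 is the MOM ether of commercial 1.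

**10 ⇒ 8 + 9; 8 ⇒ 7.** The hydrazone is cut at C=N into aldehyde 8 and hydrazide 9, and 8 is the MOM ether of 7. The same protecting group on both phenols lets one acid step remove both later.

## Alternatives that were turned down

**Alternative 1: furan–alkyne cycloaddition.** The disconnection cuts C4a–C8a and C7–C8 of ring A. In the forward direction the acyclic substrate A1 is heated: its 4-methoxyfuran and terminal alkyne undergo an intramolecular [4+2] cycloaddition, ring B closes as the tether ring, and the oxa-bridge opens to the C7 phenol of A2.
- For it: A2 has the ring-A phenol free and the pendant phenol protected, and the two carbinols carry orthogonal groups (silyl ether and pivalate). The aldehyde on C2 can then be made by a plain deprotection and oxidation. On this point the alternative is stronger than the chosen route, which has to separate two carboxyl groups. The ring-forming step needs no reagent and cannot scramble stereocentres that already exist.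
- Against it: A1 must already hold C1 and C2 in an open chain. C1 is a propargylic, benzylic methine next to C2, so both centres need separate asymmetric steps. A1 also needs a trisubstituted alkene of fixed geometry joined to an acid-sensitive 3-alkoxyfuran. The alkyne is unactivated, so the cycloaddition needs high temperature, and the 2-alkenylfuran can also react as an exocyclic diene.
- Comparison: the chosen route creates ring B and both stereocentres in one catalytic step from two fragments that take three and two steps to make. In exchange it accepts the risk of a new reaction and a carboxyl differentiation.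

**Alternative 2: Ireland–Claisen ring contraction.** The disconnection cuts C2–C3. In the forward direction the ketene silyl acetal of the ten-membered E-allylic lactone A3 rearranges, contracts the ring to ring B and gives acid A4 with a carboxyl on C2 and a vinyl group on C3.
- For it: the rearrangement is well understood, it passes stereochemistry through a cyclic transition state, and it puts the carboxyl directly on C2, the carbon that becomes the aldehyde. In predictability of the bond-forming step it is stronger than the chosen key step.
- Against it: the target has neither a C3 stereocentre nor a C4 oxygen. Both are made only to be removed. The vinyl group must lose a carbon by oxidative cleavage next to two electron-rich arenes. The C4 silyloxy group must be eliminated towards C3 without epimerising C2 or aromatising ring B. A3 is a strained medium ring with an E-alkene and an ortho-phenylene, and it needs C1 and C4 set beforehand.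
- Comparison: the chosen route has C3=C4 and both exocyclic carbons at usable oxidation levels from the Stobbe step on, and it needs three steps after the ring is formed. Its stereocontrol, however, rests on a ligand screen rather than on a cyclic transition state.

**Alternative 3: aryl-shift ring expansion of an indane.** The disconnection cuts C4–C4a. In the forward direction, buffered acetolysis of the indane bis-mesylate A5 ionises one mesylate with migration of ring A to the CH2 carbon, expands the five-membered ring to ring B, forms C3=C4, and gives the acetoxymethyl compound A6.
- For it: the migrating aryl carbon is para to an oxygen, so the shift is electronically assisted. The alkene and the six-membered ring appear in one event, and the two carbinols come out differentiated (acetate and silyl ether) without a transition metal. In carbinol differentiation it is as strong as alternative 1 and stronger than the chosen route.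
- Against it: A5 needs a quaternary carbon next to the C1 and C2 stereocentres, all made enantioselectively beforehand. Hot acetic acid threatens the MOM ethers. The tertiary cation at C3 can lose the proton on C2 and destroy that stereocentre, and the alkyl shift of C2 competes with the aryl shift. The endgame needs the acetate removed with base while the epimerisable aldehyde is present.
- Comparison: the chosen route avoids cationic rearrangements and basic late steps, and reaches its key precursor by textbook chemistry.

Key step: step 6

Remark 1: 17 and lactol 16 are ring-chain tautomers; the route delivers this equilibrium system, and 17 is taken to be the form that is isolated, as the drawn structure implies.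
Remark 2: which antipode of the ligand leads to the 1S configuration cannot be predicted; the DTBM-SEGPHOS enantiomer is chosen by trial.

## Route

Step 1
Reactants: 1 6-bromovanillin (2-bromo-4-hydroxy-5-methoxybenzaldehyde)
Product: 2 2-bromo-5-methoxy-4-(methoxymethoxy)benzaldehyde
Conditions: MeOCH2Cl (1.3 equiv), iPr2NEt (1.5 equiv), CH2Cl2, 0 °C → rt
Reagents that add atoms: chloromethyl methyl ether, COCCl
Why: O-alkylation of the phenol (Williamson-type acetal formation); the MOM ether should withstand the alkoxide of step 2 and the palladium/alkoxide conditions of step 6, and falls together with the tert-butyl ester in step 7.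

Step 2
Reactants: 2 2-bromo-5-methoxy-4-(methoxymethoxy)benzaldehyde; 3 dimethyl succinate
Product: 5 (3E)-4-[2-bromo-5-methoxy-4-(methoxymethoxy)phenyl]-3-(methoxycarbonyl)but-3-enoic acid, via paraconic ester 4 (not isolated)
Conditions: NaOMe (2.5 equiv), MeOH, reflux; then 1 M HCl, 0 °C
Reagents that add atoms: none
Why: Stobbe condensation: aldol addition, lactonisation to 4 and E1cB ring opening should give the alkylidene half-ester with the free acid on the CH2 arm. The E isomer (aryl cis to the CH2CO2H arm) is the usual, thermodynamically preferred outcome with aromatic aldehydes and can be purified by crystallisation.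

Step 3
Reactants: 5 (3E)-4-[2-bromo-5-methoxy-4-(methoxymethoxy)phenyl]-3-(methoxycarbonyl)but-3-enoic acid
Product: 6 4-tert-butyl 1-methyl (2E)-2-{[2-bromo-5-methoxy-4-(methoxymethoxy)phenyl]methylidene}butanedioate
Conditions: Cl3CC(=NH)OtBu (2 equiv), CH2Cl2/cyclohexane, rt
Reagents that add atoms: tert-butyl 2,2,2-trichloroacetimidate, CC(C)(C)OC(=N)C(Cl)(Cl)Cl
Why: Imidate esterification: the carboxylic acid itself activates the imidate, so no strong acid or base is needed, and the MOM ether and the alkene geometry should be untouched. The tert-butyl ester keeps the C2 carboxyl distinct from the conjugated methyl ester.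

Step 4
Reactants: 7 vanillin
Product: 8 3-methoxy-4-(methoxymethoxy)benzaldehyde
Conditions: MeOCH2Cl (1.3 equiv), iPr2NEt (1.5 equiv), CH2Cl2, 0 °C → rt
Reagents that add atoms: chloromethyl methyl ether, COCCl
Why: Same phenol protection as in step 1; a free para-phenoxide would make the derived diazo compound and carbene too electron-rich and unstable.

Step 5
Reactants: 8 3-methoxy-4-(methoxymethoxy)benzaldehyde; 9 p-toluenesulfonyl hydrazide
Product: 10 N'-{(E)-[3-methoxy-4-(methoxymethoxy)phenyl]methylidene}-4-methylbenzenesulfonohydrazide
Conditions: 9 (1.05 equiv), MeOH, rt
Reagents that add atoms: none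
Why: Hydrazone condensation of an aromatic aldehyde; the E-hydrazone should crystallise from methanol, and the MOM acetal is stable to the weakly acidic hydrazide.

Step 6
Reactants: 6 4-tert-butyl 1-methyl (2E)-2-{[2-bromo-5-methoxy-4-(methoxymethoxy)phenyl]methylidene}butanedioate; 10 N'-{(E)-[3-methoxy-4-(methoxymethoxy)phenyl]methylidene}-4-methylbenzenesulfonohydrazide
Product: 12 2-tert-butyl 3-methyl (1S,2R)-6-methoxy-1-[3-methoxy-4-(methoxymethoxy)phenyl]-7-(methoxymethoxy)-1,2-dihydronaphthalene-2,3-dicarboxylate, via aryldiazomethane 11 (not isolated)
Conditions: Pd2(dba)3 (2.5 mol %), DTBM-SEGPHOS (6 mol %, the enantiomer that leads to 1S), 10 (1.3 equiv), LiOtBu (2.4 equiv), 1,4-dioxane, 85 °C; AcOH quench at 0 °C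
Reagents that add atoms: none
Why: Proposed new method: zerovalent palladium inserts into the C8a–Br bond of 6 while LiOtBu converts 10 into diazo compound 11 (Bamford–Stevens release); 11 gives an arylpalladium carbene, and 1,1-migratory insertion of the C8a aryl group forms C1–C8a and a diarylmethylpalladium that cannot undergo β-hydride elimination, because both carbon neighbours of C1 are aryl ipso carbons. The closest known reaction type is the palladium-catalysed coupling of aryl halides with N-tosylhydrazones in which the insertion product is intercepted by a tethered nucleophile ([4+1] annulation); here the tether is one atom longer ([5+1]) and the nucleophile is an ester dienolate. Ring B closes when the lithium dienolate of the tert-butyl ester arm attacks C1 through its α-carbon C2, a 6-(enolexo)-exo-tet closure in which the C1–Pd bond lies outside the new ring, either directly on the η3-benzyl complex or after binding to palladium and reductive elimination. For direct attack the η3-benzyl unit must be built on the pendant guaiacyl ring, because only then does the acceptor lobe at C1 lie in the plane of ring A where the tethered C2 can reach it. C1 is controlled by the chiral bisphosphine, which distinguishes the two faces of the carbene in the insertion and, if the benzyl complex epimerises, the two diastereomeric benzyl complexes in the ring closure; C2 is not set kinetically but should settle trans to the C1 aryl group by base equilibration of its acidic, allylic α-ester hydrogen. The step needs three selectivities: carbene capture before the dienolate can arylate directly at C8a to a five-membered indene, α-attack rather than γ-attack of the dienolate, and the cis relation of C8a and C2 across C3=C4. The first should hold because the hydrazone N–H consumes base long before the weakly acidic C2 methylene does, so the arylpalladium bromide meets 11 but little dienolate; the second because γ-attack from C4 would need a four-membered ring; the third is fixed by the E geometry of 6.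

Step 7
Reactants: 12 2-tert-butyl 3-methyl (1S,2R)-6-methoxy-1-[3-methoxy-4-(methoxymethoxy)phenyl]-7-(methoxymethoxy)-1,2-dihydronaphthalene-2,3-dicarboxylate
Product: 13 (1S,2R)-7-hydroxy-1-(4-hydroxy-3-methoxyphenyl)-6-methoxy-3-(methoxycarbonyl)-1,2-dihydronaphthalene-2-carboxylic acid
Conditions: CF3CO2H/CH2Cl2 (1:3), n-C12H25SH (6 equiv), 0 °C → rt
Reagents that add atoms: none
Why: Acidolysis: the tert-butyl ester should cleave by loss of the tert-butyl cation and the two aryl MOM acetals through the methoxymethyl cation, which the thiol traps before it can alkylate the electron-rich rings. The methyl ester is inert, and the dihydronaphthalene diester core has no allylic C–O bond and tolerates acid, so C1 and C2 are not touched.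

Step 8
Reactants: 13 (1S,2R)-7-hydroxy-1-(4-hydroxy-3-methoxyphenyl)-6-methoxy-3-(methoxycarbonyl)-1,2-dihydronaphthalene-2-carboxylic acid
Product: 15 (9S,9aR)-7-hydroxy-9-(4-hydroxy-3-methoxyphenyl)-6-methoxy-9,9a-dihydronaphtho[2,3-c]furan-1(3H)-one, via hydroxy acid 14 (not isolated)
Conditions: iBu2AlH (6 equiv), THF, −78 → −40 °C; aq. potassium sodium tartrate, then 1 M HCl (pH 3); PPTS (cat.), CH2Cl2, rt
Reagents that add atoms: none
Why: Ester reduction with the acid masked as its carboxylate: iBu2AlH first deprotonates the acid and the phenols, then should reduce the cinnamate-type methyl ester 1,2 to the allylic alcohol (the reaction type used to reduce free-phenol ferulate esters), while the hindered aluminium carboxylate is inert at low temperature. Mild acid then closes 14 to the γ-lactone; C2 is α to a carboxylate during the reduction and is not epimerised.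

Step 9
Reactants: 15 (9S,9aR)-7-hydroxy-9-(4-hydroxy-3-methoxyphenyl)-6-methoxy-9,9a-dihydronaphtho[2,3-c]furan-1(3H)-one
Product: 17 (1S,2R)-7-hydroxy-1-(4-hydroxy-3-methoxyphenyl)-3-(hydroxymethyl)-6-methoxy-1,2-dihydronaphthalene-2-carbaldehyde, via lactol 16 (not isolated)
Conditions: iBu2AlH (3.5 equiv), THF, −78 °C; MeOH at −78 °C, then aq. potassium sodium tartrate
Reagents that add atoms: none
Why: Half-reduction of a γ-lactone to the lactol: the first two equivalents of hydride are consumed by the phenols, and the aluminium hemiacetal should be stable at −78 °C and collapse only on work-up to 16, the ring-closed tautomer of 17. The neutral work-up avoids acid (ionisation of the allylic C–O bond) and base (epimerisation at C2, migration of C3=C4), and no protecting group remains to be removed.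

## Compound list

1 | 6-bromovanillin (2-bromo-4-hydroxy-5-methoxybenzaldehyde) | O=Cc1cc(OC)c(O)cc1Br | starting material
2 | 2-bromo-5-methoxy-4-(methoxymethoxy)benzaldehyde | COCOc1cc(Br)c(C=O)cc1OC | intermediate
3 | dimethyl succinate | COC(=O)CCC(=O)OC | starting material
4 | methyl 2-[2-bromo-5-methoxy-4-(methoxymethoxy)phenyl]-5-oxooxolane-3-carboxylate (paraconic ester; racemic mixture of diastereomers, not isolated) | COC(=O)C1CC(=O)OC1c1cc(OC)c(OCOC)cc1Br | intermediate
5 | (3E)-4-[2-bromo-5-methoxy-4-(methoxymethoxy)phenyl]-3-(methoxycarbonyl)but-3-enoic acid | OC(=O)C/C(C(=O)OC)=C\c1cc(OC)c(OCOC)cc1Br | intermediate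
6 | 4-tert-butyl 1-methyl (2E)-2-{[2-bromo-5-methoxy-4-(methoxymethoxy)phenyl]methylidene}butanedioate | CC(C)(C)OC(=O)C/C(C(=O)OC)=C\c1cc(OC)c(OCOC)cc1Br | intermediate
7 | vanillin | COc1cc(C=O)ccc1O | starting material
8 | 3-methoxy-4-(methoxymethoxy)benzaldehyde | COCOc1ccc(C=O)cc1OC | intermediate
9 | p-toluenesulfonyl hydrazide | Cc1ccc(S(=O)(=O)NN)cc1 | starting material
10 | N'-{(E)-[3-methoxy-4-(methoxymethoxy)phenyl]methylidene}-4-methylbenzenesulfonohydrazide | COCOc1ccc(/C=N/NS(=O)(=O)c2ccc(C)cc2)cc1OC | intermediate
11 | 4-(diazomethyl)-2-methoxy-1-(methoxymethoxy)benzene (not isolated) | COCOc1ccc(C=[N+]=[N-])cc1OC | intermediate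
12 | 2-tert-butyl 3-methyl (1S,2R)-6-methoxy-1-[3-methoxy-4-(methoxymethoxy)phenyl]-7-(methoxymethoxy)-1,2-dihydronaphthalene-2,3-dicarboxylate | COc1cc([C@H]2c3cc(OCOC)c(OC)cc3C=C(C(=O)OC)[C@@H]2C(=O)OC(C)(C)C)ccc1OCOC | intermediate
13 | (1S,2R)-7-hydroxy-1-(4-hydroxy-3-methoxyphenyl)-6-methoxy-3-(methoxycarbonyl)-1,2-dihydronaphthalene-2-carboxylic acid | COc1cc([C@H]2c3cc(O)c(OC)cc3C=C(C(=O)OC)[C@@H]2C(=O)O)ccc1O | intermediate
14 | (1S,2R)-7-hydroxy-1-(4-hydroxy-3-methoxyphenyl)-3-(hydroxymethyl)-6-methoxy-1,2-dihydronaphthalene-2-carboxylic acid (not isolated) | COc1cc([C@H]2c3cc(O)c(OC)cc3C=C(CO)[C@@H]2C(=O)O)ccc1O | intermediate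
15 | (9S,9aR)-7-hydroxy-9-(4-hydroxy-3-methoxyphenyl)-6-methoxy-9,9a-dihydronaphtho[2,3-c]furan-1(3H)-one | COc1cc([C@H]2c3cc(O)c(OC)cc3C=C3COC(=O)[C@@H]32)ccc1O | intermediate
16 | (9S,9aR)-9-(4-hydroxy-3-methoxyphenyl)-6-methoxy-1,3,9,9a-tetrahydronaphtho[2,3-c]furan-1,7-diol (lactol, both epimers at the hemiacetal carbon, not isolated) | COc1cc([C@H]2c3cc(O)c(OC)cc3C=C3COC(O)[C@@H]32)ccc1O | intermediate
17 | (1S,2R)-7-hydroxy-1-(4-hydroxy-3-methoxyphenyl)-3-(hydroxymethyl)-6-methoxy-1,2-dihydronaphthalene-2-carbaldehyde (CNP0591394.1) | COc1cc([C@H]2c3cc(O)c(OC)cc3C=C(CO)[C@@H]2C=O)ccc1O | target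

## Step count and risk

Total step count: 9 (steps 1–3 to 6, steps 4–5 to 10, then steps 6–9).
Longest linear sequence: 7 steps (1 → 2 → 5 → 6 → 12 → 13 → 15 → 17; steps 1, 2, 3, 6, 7, 8, 9).

Least certain steps, riskiest first:

**Step 6 (key step).** Several processes can divert it:
- Direct intramolecular α-arylation of the dienolate at C8a, closing a five-membered ring, if enolate formation outruns carbene capture.
- Dipolar cycloaddition of 11 to the acrylate double bond, or carbene dimerisation, if the diazo concentration rises.
- Loss of enantioselectivity, if neither the insertion nor the ring closure is well discriminated by the ligand.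
- Base-induced migration of C3=C4 to C2=C3, or aromatisation of ring B, in the product.

The fallback sets out from 8 and 3 and returns at 13, using known chemistry. Stobbe condensation of 8 with 3 (NaOMe, MeOH) would give the half-ester (E)-4-[3-methoxy-4-(methoxymethoxy)phenyl]-3-(methoxycarbonyl)but-3-enoic acid F1. The imidate esterification of step 3 would give the mixed diester 4-tert-butyl 1-methyl (E)-2-[3-methoxy-4-(methoxymethoxy)benzylidene]succinate F2. Its lithium dienolate (LiN(iPr)2, THF, −78 °C, cold AcOH quench) should add through the α-carbon to a second equivalent of 8 to give the aldol adduct F3. Treating F3 with CF3CO2H/CH2Cl2 and the thiol scavenger should ionise the benzylic alcohol; the cation closes onto ring A para to the methoxy group (Friedel–Crafts closure, the established acid route to this skeleton), and the tert-butyl and MOM groups fall in the same pot, giving the racemic trans half-ester F4. Preparative chromatography on a chiral stationary phase then separates the enantiomers and delivers 13. This path gives up catalytic asymmetric induction and half of the material, but every operation is of a known type.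

**Step 9.** The aluminium lactolate may open and be reduced further to the diol, the aluminium phenoxides may precipitate and stall the reduction, and C2 may epimerise or C3=C4 migrate during isolation of the free hydroxy aldehyde. The fallback sets out from 15 and returns at 17. Aminolysis of the lactone (Me(MeO)NH·HCl, Me3Al, CH2Cl2) would give the hydroxy Weinreb amide (1S,2R)-7-hydroxy-1-(4-hydroxy-3-methoxyphenyl)-3-(hydroxymethyl)-N,6-dimethoxy-N-methyl-1,2-dihydronaphthalene-2-carboxamide F5. Silylation of all three hydroxyl groups (TBSCl, imidazole, DMF) would give the tris(tert-butyldimethylsilyl) ether of the amide F6. iBu2AlH at −78 °C should stop at the chelated hemiaminal and give the open-chain tris-silylated aldehyde F7 on work-up. HF·pyridine buffered with pyridine (THF, 0 °C) then removes the three silyl groups to give 17. The aldehyde is here made from an amide that cannot be over-reduced and cannot close to a lactol until the last step.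

**Step 8.** The aluminium carboxylate may be reduced as well, conjugate reduction may compete, and the triply deprotonated substrate may aggregate so that conversion is poor. The fallback sets out from 12 and returns at 15. With the phenols and the acid still protected, iBu2AlH (2.2 equiv, CH2Cl2, −78 °C) should reduce only the unhindered conjugated methyl ester and leave the tert-butyl ester flanked by C1 and C3, giving tert-butyl (1S,2R)-3-(hydroxymethyl)-6-methoxy-1-[3-methoxy-4-(methoxymethoxy)phenyl]-7-(methoxymethoxy)-1,2-dihydronaphthalene-2-carboxylate F8. CF3CO2H/CH2Cl2/H2O at 0 °C would then cleave the tert-butyl ester, close the lactone (directly or through the allyl cation, which the neighbouring carboxyl captures) and remove both MOM groups, giving 15. The selectivity here rests on steric shielding instead of charge.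

**Step 7.** Cations released in the acidolysis may alkylate the two electron-rich rings despite the scavenger, and deprotection may be incomplete. The fallback sets out from 12 and returns at 13. HCl in MeOH (50 °C) should remove the MOM groups as the dimethyl acetal of formaldehyde and convert the tert-butyl ester into a methyl ester, giving dimethyl (1S,2R)-7-hydroxy-1-(4-hydroxy-3-methoxyphenyl)-6-methoxy-1,2-dihydronaphthalene-2,3-dicarboxylate F9. LiOH (5 equiv, THF/H2O, 0 °C → rt) should then saponify only the C2 ester, because the C7 phenoxide, para to C4a, is conjugated through C4=C3 with the C3 ester and deactivates it; acidification gives 13. Here a methanol-trapped deprotection and a base-mediated differentiation replace the one-pot acidolysis.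

## Further compounds

F1 | step 6 | (E)-4-[3-methoxy-4-(methoxymethoxy)phenyl]-3-(methoxycarbonyl)but-3-enoic acid | OC(=O)C/C(C(=O)OC)=C\c1ccc(OCOC)c(OC)c1
F2 | step 6 | 4-tert-butyl 1-methyl (E)-2-[3-methoxy-4-(methoxymethoxy)benzylidene]succinate | CC(C)(C)OC(=O)C/C(C(=O)OC)=C\c1ccc(OCOC)c(OC)c1
F3 | step 6 | 4-tert-butyl 1-methyl (E)-3-{hydroxy[3-methoxy-4-(methoxymethoxy)phenyl]methyl}-2-[3-methoxy-4-(methoxymethoxy)benzylidene]succinate (aldol adduct, racemic mixture of diastereomers) | CC(C)(C)OC(=O)C(C(O)c1ccc(OCOC)c(OC)c1)/C(C(=O)OC)=C\c1ccc(OCOC)c(OC)c1
F4 | step 6 | racemic trans-7-hydroxy-1-(4-hydroxy-3-methoxyphenyl)-6-methoxy-3-(methoxycarbonyl)-1,2-dihydronaphthalene-2-carboxylic acid (both enantiomers) | COc1cc([C@H]2c3cc(O)c(OC)cc3C=C(C(=O)OC)[C@@H]2C(=O)O)ccc1O.COc1cc([C@@H]2c3cc(O)c(OC)cc3C=C(C(=O)OC)[C@H]2C(=O)O)ccc1O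
F5 | step 9 | (1S,2R)-7-hydroxy-1-(4-hydroxy-3-methoxyphenyl)-3-(hydroxymethyl)-N,6-dimethoxy-N-methyl-1,2-dihydronaphthalene-2-carboxamide | COc1cc([C@H]2c3cc(O)c(OC)cc3C=C(CO)[C@@H]2C(=O)N(C)OC)ccc1O
F6 | step 9 | (1S,2R)-7-(tert-butyldimethylsilyloxy)-1-[4-(tert-butyldimethylsilyloxy)-3-methoxyphenyl]-3-[(tert-butyldimethylsilyloxy)methyl]-N,6-dimethoxy-N-methyl-1,2-dihydronaphthalene-2-carboxamide | COc1cc([C@H]2c3cc(O[Si](C)(C)C(C)(C)C)c(OC)cc3C=C(CO[Si](C)(C)C(C)(C)C)[C@@H]2C(=O)N(C)OC)ccc1O[Si](C)(C)C(C)(C)C
F7 | step 9 | (1S,2R)-7-(tert-butyldimethylsilyloxy)-1-[4-(tert-butyldimethylsilyloxy)-3-methoxyphenyl]-3-[(tert-butyldimethylsilyloxy)methyl]-6-methoxy-1,2-dihydronaphthalene-2-carbaldehyde | COc1cc([C@H]2c3cc(O[Si](C)(C)C(C)(C)C)c(OC)cc3C=C(CO[Si](C)(C)C(C)(C)C)[C@@H]2C=O)ccc1O[Si](C)(C)C(C)(C)C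
F8 | step 8 | tert-butyl (1S,2R)-3-(hydroxymethyl)-6-methoxy-1-[3-methoxy-4-(methoxymethoxy)phenyl]-7-(methoxymethoxy)-1,2-dihydronaphthalene-2-carboxylate | COc1cc([C@H]2c3cc(OCOC)c(OC)cc3C=C(CO)[C@@H]2C(=O)OC(C)(C)C)ccc1OCOC
F9 | step 7 | dimethyl (1S,2R)-7-hydroxy-1-(4-hydroxy-3-methoxyphenyl)-6-methoxy-1,2-dihydronaphthalene-2,3-dicarboxylate | COc1cc([C@H]2c3cc(O)c(OC)cc3C=C(C(=O)OC)[C@@H]2C(=O)OC)ccc1O
A1 | alternative 1 | 3-[(tert-butyldimethylsilyloxy)methyl]-4-(4-methoxyfuran-2-yl)-2-{1-[3-methoxy-4-(methoxymethoxy)phenyl]prop-2-ynyl}but-3-enyl pivalate (furan–alkyne cycloaddition substrate, configuration as in the SMILES) | COc1cc([C@@H](C#C)[C@@H](COC(=O)C(C)(C)C)/C(CO[Si](C)(C)C(C)(C)C)=C\c2cc(OC)co2)ccc1OCOC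
A2 | alternative 1 | {trans-3-[(tert-butyldimethylsilyloxy)methyl]-7-hydroxy-6-methoxy-1-[3-methoxy-4-(methoxymethoxy)phenyl]-1,2-dihydronaphthalen-2-yl}methyl pivalate (product of the key step, configuration as in the SMILES) | COc1cc([C@H]2c3cc(O)c(OC)cc3C=C(CO[Si](C)(C)C(C)(C)C)[C@@H]2COC(=O)C(C)(C)C)ccc1OCOC
A3 | alternative 2 | benzo-fused ten-membered (E)-allylic lactone carrying the C1 aryl group and the C4 tert-butyldimethylsilyl ether (Ireland–Claisen substrate, configuration as in the SMILES) | COc1cc([C@@H]2CC(=O)OC/C=C/[C@H](O[Si](C)(C)C(C)(C)C)c3cc(OC)c(OCOC)cc32)ccc1OCOC
A4 | alternative 2 | 4-(tert-butyldimethylsilyloxy)-3-ethenyl-6-methoxy-1-[3-methoxy-4-(methoxymethoxy)phenyl]-7-(methoxymethoxy)-1,2,3,4-tetrahydronaphthalene-2-carboxylic acid (product of the key step, configuration as in the SMILES) | COc1cc([C@H]2c3cc(OCOC)c(OC)cc3[C@@H](O[Si](C)(C)C(C)(C)C)[C@H](C=C)[C@@H]2C(=O)O)ccc1OCOC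
A5 | alternative 3 | {trans-5-methoxy-3-[3-methoxy-4-(methoxymethoxy)phenyl]-6-(methoxymethoxy)-2-[(triisopropylsilyloxy)methyl]indane-1,1-diyl}dimethanol bis(methanesulfonate) (ring-expansion substrate, configuration as in the SMILES) | COc1cc([C@H]2c3cc(OCOC)c(OC)cc3C(COS(C)(=O)=O)(COS(C)(=O)=O)[C@@H]2CO[Si](C(C)C)(C(C)C)C(C)C)ccc1OCOC
A6 | alternative 3 | {trans-6-methoxy-1-[3-methoxy-4-(methoxymethoxy)phenyl]-7-(methoxymethoxy)-2-[(triisopropylsilyloxy)methyl]-1,2-dihydronaphthalen-3-yl}methyl acetate (product of the key step, configuration as in the SMILES) | COc1cc([C@H]2c3cc(OCOC)c(OC)cc3C=C(COC(C)=O)[C@@H]2CO[Si](C(C)C)(C(C)C)C(C)C)ccc1OCOC
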